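**Retrosynthetic overview**

1. Numbering: each half runs C1 (ester C=O), C2–C4 (oxazole carbons, C4 = ring position 2), C5–C14 (chain), C15 (CMe2), C16–C19; primes mark the methoxy half. The strategy rests on the E alkene C5=C6, which sits on oxazole carbon C4 of the epoxide half: C5 is an oxazol-2-ylmethyl carbon that a phosphoryl group makes acidic, and C6 is the carbonyl carbon of the γ,δ-epoxy enal C6–C7=C8–C9/C10 (oxirane).
2. The last C–C bond is C5=C6, formed by intramolecular Horner–Wadsworth–Emmons olefination, which closes the 30-membered macrodiolide. The seco diester 40 comes from two Yamaguchi esterifications (O14'–C1 with phosphonate acid 35, O14–C1' with enal alcohol 16).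
3. Methoxy half: the Z,Z,Z-triene C7'–C12' comes from (Z)-1,2-dichloroethene by two Sonogashira couplings and a Zn(Cu/Ag) reduction; its oxazole is built from L-serine and an aldol-derived acid that carries C6'.
4. Epoxide half: a C11≡C12 alkyne is coupled with (Z)-3-iodoallyl alcohol, then Sharpless cis-epoxidation (C9, C10), Lindlar reduction (Z-C11=C12) and a Wittig reaction give the enal.
5. Both halves come from one aldehyde 6 (Kiyooka aldol sets C16 = C16'); C14 and C14' are set by enantiomeric catalyst-controlled propargylations. Ring order: oxirane (step 8), methoxy-half oxazole (step 18; the other oxazole is bought), macrocycle (step 27).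

Key step: step 27

Remark: read from the SMILES, C14 is S and C14' is R (C16 and C16' both S, C6' R, C9 S, C10 R), so the two halves need the C4-epimeric homopropargylic alcohols 8 and 17.
Remark: the facial sense of the catalyst-controlled steps 1, 5, 12 and 14 is assigned from the accepted transition-state models and is not certain; if a sense proves opposite, the antipodal catalyst is used and the route is unchanged.

**Route**

Step 1
Reactants: 1 (E)-but-2-enal (crotonaldehyde); 2 1-methoxy-2-methyl-1-(trimethylsilyloxy)prop-1-ene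
Product: 3 methyl (3S,4E)-3-hydroxy-2,2-dimethylhex-4-enoate
Conditions: N-Ts-D-valine, BH3·THF, CH2Cl2, 0 °C → rt; then 1 and 2, −78 °C; aq. HCl/THF work-up
Reagents that add atoms: none
Why: Kiyooka-type Mukaiyama aldol in which the D-valine-derived N-tosyl oxazaborolidinone binds the aldehyde and should expose its Re face to the ketene acetal, setting C16 (S) beside the new quaternary C15.

Step 2
Reactants: 3 methyl (3S,4E)-3-hydroxy-2,2-dimethylhex-4-enoate
Product: 4 methyl (3S,4E)-2,2-dimethyl-3-(triethylsilyloxy)hex-4-enoate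
Conditions: TESOTf, 2,6-lutidine, CH2Cl2, −78 → 0 °C
Reagents that add atoms: triethylsilyl trifluoromethanesulfonate, CC[Si](CC)(CC)OS(=O)(=O)C(F)(F)F
Why: Silylation with a silyl triflate and a hindered base is the standard way to protect a neopentyl-type secondary allylic alcohol without retro-aldol cleavage.

Step 3
Reactants: 4 methyl (3S,4E)-2,2-dimethyl-3-(triethylsilyloxy)hex-4-enoate
Product: 5 (3S,4E)-2,2-dimethyl-3-(triethylsilyloxy)hex-4-en-1-ol
Conditions: i-Bu2AlH (2.5 equiv), CH2Cl2, −78 → 0 °C; aq. potassium sodium tartrate work-up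
Reagents that add atoms: none
Why: Hydride reduction of the ester to the primary alcohol with i-Bu2AlH, which leaves the silyl ether and the isolated alkene untouched.

Step 4
Reactants: 5 (3S,4E)-2,2-dimethyl-3-(triethylsilyloxy)hex-4-en-1-ol
Product: 6 (3S,4E)-2,2-dimethyl-3-(triethylsilyloxy)hex-4-enal
Conditions: Dess–Martin periodinane, CH2Cl2, 0 °C → rt
Reagents that add atoms: none
Why: Dess–Martin oxidation of a primary alcohol to an aldehyde that has no α-hydrogen and so can neither enolise nor epimerise.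

Step 5
Reactants: 6 (3S,4E)-2,2-dimethyl-3-(triethylsilyloxy)hex-4-enal; 7 allenylboronic acid pinacol ester
Product: 8 (4S,6S,7E)-5,5-dimethyl-6-(triethylsilyloxy)non-7-en-1-yn-4-ol
Conditions: (S)-TRIP [(S)-3,3'-bis(2,4,6-triisopropylphenyl)-1,1'-binaphthyl-2,2'-diyl hydrogen phosphate] (10 mol%), 4 Å MS, toluene, −20 → 0 °C
Reagents that add atoms: none
Why: Chiral-phosphoric-acid-catalysed propargylation in which the allenylboronate adds through a six-membered chair transition state to the Si face selected by (S)-TRIP, setting C14 (S) under catalyst control because the quaternary carbon insulates the existing stereocentre.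

Step 6
Reactants: 9 ethyl (2Z)-3-iodoprop-2-enoate
Product: 10 (2Z)-3-iodoprop-2-en-1-ol
Conditions: i-Bu2AlH (2.2 equiv), CH2Cl2, −78 → 0 °C
Reagents that add atoms: none
Why: 1,2-Reduction of the enoate with i-Bu2AlH gives the allylic alcohol and keeps the Z vinyl iodide.

Step 7
Reactants: 8 (4S,6S,7E)-5,5-dimethyl-6-(triethylsilyloxy)non-7-en-1-yn-4-ol; 10 (2Z)-3-iodoprop-2-en-1-ol
Product: 11 (2Z,7S,9S,10E)-8,8-dimethyl-9-(triethylsilyloxy)dodeca-2,10-dien-4-yne-1,7-diol
Conditions: PdCl2(PPh3)2 (3 mol%), CuI (6 mol%), i-Pr2NH, THF, rt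
Reagents that add atoms: none
Why: Sonogashira coupling of a terminal alkyne with a Z vinyl iodide proceeds with retention of alkene geometry and tolerates both free hydroxyl groups.

Step 8
Reactants: 11 (2Z,7S,9S,10E)-8,8-dimethyl-9-(triethylsilyloxy)dodeca-2,10-dien-4-yne-1,7-diol
Product: 12 {(2S,3R)-3-[(4S,6S,7E)-4-hydroxy-5,5-dimethyl-6-(triethylsilyloxy)non-7-en-1-yn-1-yl]oxiran-2-yl}methanol
Conditions: Ti(OiPr)4 (1.2 equiv), L-(+)-diethyl tartrate (1.4 equiv), t-BuOOH, 4 Å MS, CH2Cl2, −20 °C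
Reagents that add atoms: tert-butyl hydroperoxide, CC(C)(C)OO
Why: Sharpless asymmetric epoxidation of the Z allylic alcohol, where the L-(+)-tartrate complex delivers oxygen to the face that gives the (2S,3R) cis-oxirane (C9 S, C10 R) and only the allylic-alcohol alkene is engaged.

Step 9
Reactants: 12 {(2S,3R)-3-[(4S,6S,7E)-4-hydroxy-5,5-dimethyl-6-(triethylsilyloxy)non-7-en-1-yn-1-yl]oxiran-2-yl}methanol
Product: 13 {(2S,3R)-3-[(1Z,4S,6S,7E)-4-hydroxy-5,5-dimethyl-6-(triethylsilyloxy)nona-1,7-dien-1-yl]oxiran-2-yl}methanol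
Conditions: H2 (1 atm), Pd/CaCO3 poisoned with Pb(OAc)2 (Lindlar catalyst), quinoline, EtOAc, 0 °C
Reagents that add atoms: none
Why: Lindlar semi-hydrogenation adds H2 syn to the alkyne to give the Z C11=C12 alkene, and the quinoline-poisoned surface should stop at the alkene and spare the oxirane and the E-propenyl group.

Step 10
Reactants: 13 {(2S,3R)-3-[(1Z,4S,6S,7E)-4-hydroxy-5,5-dimethyl-6-(triethylsilyloxy)nona-1,7-dien-1-yl]oxiran-2-yl}methanol
Product: 14 (2R,3R)-3-[(1Z,4S,6S,7E)-4-hydroxy-5,5-dimethyl-6-(triethylsilyloxy)nona-1,7-dien-1-yl]oxirane-2-carbaldehyde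
Conditions: TEMPO (10 mol%), PhI(OAc)2, CH2Cl2, 0 °C → rt; used at once
Reagents that add atoms: none
Why: Oxoammonium (TEMPO/PhI(OAc)2) oxidation is selective for the primary alcohol over the hindered secondary C14 hydroxyl and is mild enough for a cis-epoxy aldehyde (the descriptor at the oxirane carbon changes only through CIP priority).

Step 11
Reactants: 14 (2R,3R)-3-[(1Z,4S,6S,7E)-4-hydroxy-5,5-dimethyl-6-(triethylsilyloxy)nona-1,7-dien-1-yl]oxirane-2-carbaldehyde; 15 (triphenylphosphoranylidene)acetaldehyde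
Product: 16 (2E)-3-{(2S,3R)-3-[(1Z,4S,6S,7E)-4-hydroxy-5,5-dimethyl-6-(triethylsilyloxy)nona-1,7-dien-1-yl]oxiran-2-yl}prop-2-enal
Conditions: toluene, rt
Reagents that add atoms: none
Why: Wittig reaction of a stabilised ylide gives the E enal, and a single homologation is expected because the α-oxygenated epoxy aldehyde is more electrophilic than the product enal.

Step 12
Reactants: 6 (3S,4E)-2,2-dimethyl-3-(triethylsilyloxy)hex-4-enal; 7 allenylboronic acid pinacol ester
Product: 17 (4R,6S,7E)-5,5-dimethyl-6-(triethylsilyloxy)non-7-en-1-yn-4-ol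
Conditions: (R)-TRIP (10 mol%), 4 Å MS, toluene, −20 → 0 °C
Reagents that add atoms: none
Why: The same chiral-phosphoric-acid-catalysed propargylation with the antipodal catalyst, which directs the allenylboronate to the Re face and sets C14' (R).

Step 13
Reactants: 17 (4R,6S,7E)-5,5-dimethyl-6-(triethylsilyloxy)non-7-en-1-yn-4-ol; 18 (Z)-1,2-dichloroethene (5 equiv)
Product: 19 (1Z,6R,8S,9E)-1-chloro-7,7-dimethyl-8-(triethylsilyloxy)undeca-1,9-dien-3-yn-6-ol
Conditions: Pd(PPh3)4 (5 mol%), CuI (10 mol%), n-BuNH2, Et2O, rt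
Reagents that add atoms: none
Why: Sonogashira mono-coupling on an excess of (Z)-1,2-dichloroethene gives the Z chloroenyne with retention of geometry, the second C–Cl bond reacting more slowly.

Step 14
Reactants: 20 3-(triisopropylsilyl)prop-2-ynal; 21 1-methoxy-1-(trimethylsilyloxy)ethene
Product: 23 methyl (3R)-3-hydroxy-5-(triisopropylsilyl)pent-4-ynoate, via trimethylsilyl ether 22 (not isolated)
Conditions: Ti(OiPr)4, (R)-2'-[(3-bromo-5-tert-butyl-2-hydroxybenzylidene)amino]-1,1'-binaphthalen-2-ol, 3,5-di-tert-butylsalicylic acid (5 mol%), Et2O, −10 °C; then 1 M HCl, THF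
Reagents that add atoms: none
Why: Carreira catalytic Mukaiyama acetate aldol, a reaction developed for silyl ynals, in which the chiral titanium complex should direct the ketene acetal to the Re face to set C6' (R) before the silyl ether is cleaved on acidic work-up.

Step 15
Reactants: 23 methyl (3R)-3-hydroxy-5-(triisopropylsilyl)pent-4-ynoate
Product: 24 methyl (3R)-3-methoxy-5-(triisopropylsilyl)pent-4-ynoate
Conditions: Me3OBF4, 1,8-bis(dimethylamino)naphthalene, CH2Cl2, rt
Reagents that add atoms: trimethyloxonium tetrafluoroborate, C[O+](C)C.F[B-](F)(F)F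
Why: O-Methylation with Meerwein's salt and a non-nucleophilic base avoids the retro-aldol and β-elimination pathways open to a β-hydroxy ester under basic alkylation.

Step 16
Reactants: 24 methyl (3R)-3-methoxy-5-(triisopropylsilyl)pent-4-ynoate
Product: 25 (3R)-3-methoxy-5-(triisopropylsilyl)pent-4-ynoic acid
Conditions: LiOH, THF/H2O, 0 °C; then 1 M HCl
Reagents that add atoms: lithium hydroxide, [Li+].[OH-]
Why: Saponification of the methyl ester at 0 °C, conditions under which the triisopropylsilyl alkyne and the β-methoxy group are stable.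

Step 17
Reactants: 25 (3R)-3-methoxy-5-(triisopropylsilyl)pent-4-ynoic acid; 26 methyl L-serinate hydrochloride
Product: 27 methyl N-[(3R)-3-methoxy-5-(triisopropylsilyl)pent-4-ynoyl]-L-serinate
Conditions: EDC·HCl, HOBt, i-Pr2NEt, CH2Cl2, 0 °C → rt
Reagents that add atoms: none
Why: Carbodiimide/HOBt amide coupling acylates the amine selectively over the serine hydroxyl.

Step 18
Reactants: 27 methyl N-[(3R)-3-methoxy-5-(triisopropylsilyl)pent-4-ynoyl]-L-serinate
Product: 29 methyl 2-[(2R)-2-methoxy-4-(triisopropylsilyl)but-3-yn-1-yl]-1,3-oxazole-4-carboxylate, via oxazoline 28 (not isolated)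
Conditions: Deoxo-Fluor, CH2Cl2, −20 °C; then BrCCl3, DBU, 0 °C → rt
Reagents that add atoms: none
Why: Wipf–Williams oxazole synthesis, in which fluorinative cyclodehydration of the β-hydroxy amide gives the oxazoline and bromination/dehydrobromination at the ester-bearing carbon aromatises it.

Step 19
Reactants: 29 methyl 2-[(2R)-2-methoxy-4-(triisopropylsilyl)but-3-yn-1-yl]-1,3-oxazole-4-carboxylate
Product: 30 methyl 2-[(2R)-2-methoxybut-3-yn-1-yl]-1,3-oxazole-4-carboxylate
Conditions: Bu4NF, AcOH, THF, 0 °C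
Reagents that add atoms: none
Why: Fluoride-induced protodesilylation of the silyl alkyne, buffered with acetic acid so that the oxazolylmethyl position is not deprotonated and methanol is not eliminated.

Step 20
Reactants: 19 (1Z,6R,8S,9E)-1-chloro-7,7-dimethyl-8-(triethylsilyloxy)undeca-1,9-dien-3-yn-6-ol; 30 methyl 2-[(2R)-2-methoxybut-3-yn-1-yl]-1,3-oxazole-4-carboxylate
Product: 31 methyl 2-[(2R,5Z,10R,12S,13E)-10-hydroxy-2-methoxy-11,11-dimethyl-12-(triethylsilyloxy)pentadeca-5,13-diene-3,7-diyn-1-yl]-1,3-oxazole-4-carboxylate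
Conditions: PdCl2(PhCN)2 (5 mol%), CuI (10 mol%), piperidine/THF, rt
Reagents that add atoms: none
Why: Sonogashira coupling of an alkenyl chloride under Alami–Linstrumelle conditions joins the two fragments with retention of the Z geometry to give the Z enediyne.

Step 21
Reactants: 31 methyl 2-[(2R,5Z,10R,12S,13E)-10-hydroxy-2-methoxy-11,11-dimethyl-12-(triethylsilyloxy)pentadeca-5,13-diene-3,7-diyn-1-yl]-1,3-oxazole-4-carboxylate
Product: 32 methyl 2-[(2R,3Z,5Z,7Z,10R,12S,13E)-10-hydroxy-2-methoxy-11,11-dimethyl-12-(triethylsilyloxy)pentadeca-3,5,7,13-tetraen-1-yl]-1,3-oxazole-4-carboxylate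
Conditions: Zn(Cu/Ag) [Zn dust, Cu(OAc)2, AgNO3], MeOH/H2O 1:1, 35 °C, dark
Reagents that add atoms: none
Why: Boland reduction, in which activated zinc reduces only alkynes conjugated to an alkene by syn hydrogen delivery, should turn both triple bonds into Z alkenes and leave the isolated E alkene, the ester and the silyl ether alone.

Step 22
Reactants: 33 methyl 2-(chloromethyl)-1,3-oxazole-4-carboxylate
Product: 34 methyl 2-[(diethoxyphosphoryl)methyl]-1,3-oxazole-4-carboxylate
Conditions: P(OEt)3, neat, 140 °C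
Reagents that add atoms: triethyl phosphite, CCOP(OCC)OCC
Why: Michaelis–Arbuzov reaction of an activated primary heteroarylmethyl chloride with loss of chloroethane.

Step 23
Reactants: 34 methyl 2-[(diethoxyphosphoryl)methyl]-1,3-oxazole-4-carboxylate
Product: 35 2-[(diethoxyphosphoryl)methyl]-1,3-oxazole-4-carboxylic acid
Conditions: LiOH (1.05 equiv), THF/H2O, 0 °C; then 1 M HCl
Reagents that add atoms: lithium hydroxide, [Li+].[OH-]
Why: Saponification of the electron-poor heteroaryl methyl ester is fast at 0 °C, where the phosphonate ethyl esters resist hydroxide.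

Step 24
Reactants: 32 methyl 2-[(2R,3Z,5Z,7Z,10R,12S,13E)-10-hydroxy-2-methoxy-11,11-dimethyl-12-(triethylsilyloxy)pentadeca-3,5,7,13-tetraen-1-yl]-1,3-oxazole-4-carboxylate; 35 2-[(diethoxyphosphoryl)methyl]-1,3-oxazole-4-carboxylic acid
Product: 37 methyl 2-[(2R,3Z,5Z,7Z,10R,12S,13E)-10-({2-[(diethoxyphosphoryl)methyl]-1,3-oxazole-4-carbonyl}oxy)-2-methoxy-11,11-dimethyl-12-(triethylsilyloxy)pentadeca-3,5,7,13-tetraen-1-yl]-1,3-oxazole-4-carboxylate, via mixed anhydride 36 (not isolated)
Conditions: 35, 2,4,6-Cl3C6H2COCl, Et3N, THF, rt; then 32, DMAP, toluene, rt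
Reagents that add atoms: 2,4,6-trichlorobenzoyl chloride, O=C(Cl)c1c(Cl)cc(Cl)cc1Cl (its aroyl group is carried only by intermediate 36 and none of its atoms stay in 37)
Why: Yamaguchi esterification, in which DMAP transfers the oxazole acyl group from the mixed anhydride to the hindered secondary C14' hydroxyl.

Step 25
Reactants: 37 methyl 2-[(2R,3Z,5Z,7Z,10R,12S,13E)-10-({2-[(diethoxyphosphoryl)methyl]-1,3-oxazole-4-carbonyl}oxy)-2-methoxy-11,11-dimethyl-12-(triethylsilyloxy)pentadeca-3,5,7,13-tetraen-1-yl]-1,3-oxazole-4-carboxylate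
Product: 38 2-[(2R,3Z,5Z,7Z,10R,12S,13E)-10-({2-[(diethoxyphosphoryl)methyl]-1,3-oxazole-4-carbonyl}oxy)-2-methoxy-11,11-dimethyl-12-(triethylsilyloxy)pentadeca-3,5,7,13-tetraen-1-yl]-1,3-oxazole-4-carboxylic acid
Conditions: LiOH (1.5 equiv), THF/H2O 3:1, 0 °C; then cold 1 M HCl to pH 4
Reagents that add atoms: lithium hydroxide, [Li+].[OH-]
Why: Chemoselective saponification, since hydroxide attacks the unhindered methyl ester far faster than the secondary ester shielded by the adjacent quaternary carbon or the P–OEt groups.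

Step 26
Reactants: 38 2-[(2R,3Z,5Z,7Z,10R,12S,13E)-10-({2-[(diethoxyphosphoryl)methyl]-1,3-oxazole-4-carbonyl}oxy)-2-methoxy-11,11-dimethyl-12-(triethylsilyloxy)pentadeca-3,5,7,13-tetraen-1-yl]-1,3-oxazole-4-carboxylic acid; 16 (2E)-3-{(2S,3R)-3-[(1Z,4S,6S,7E)-4-hydroxy-5,5-dimethyl-6-(triethylsilyloxy)nona-1,7-dien-1-yl]oxiran-2-yl}prop-2-enal
Product: 40 seco phosphonate aldehyde [(1Z,4S,6S,7E)-5,5-dimethyl-1-{(2R,3S)-3-[(1E)-3-oxoprop-1-en-1-yl]oxiran-2-yl}-6-(triethylsilyloxy)nona-1,7-dien-4-yl ester of acid 38], via mixed anhydride 39 (not isolated)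
Conditions: 38, 2,4,6-Cl3C6H2COCl, Et3N, toluene, rt; then 16, DMAP, toluene, rt
Reagents that add atoms: 2,4,6-trichlorobenzoyl chloride, O=C(Cl)c1c(Cl)cc(Cl)cc1Cl (its aroyl group is carried only by intermediate 39 and none of its atoms stay in 40)
Why: Yamaguchi esterification of the hindered C14 hydroxyl, carried out with Et3N/DMAP and no lithium salt so that the phosphonate is not ionised and the enal and oxirane are left intact.

Step 27
Reactants: 40 seco phosphonate aldehyde
Product: 41 macrocyclic bis-triethylsilyl ether (16,16'-di-O-triethylsilyl derivative of the target)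
Conditions: LiCl (10 equiv), DBU (5 equiv), MeCN, rt, slow addition of 40 to a final 1 mM
Reagents that add atoms: none
Why: Lithium chloride chelates the phosphoryl oxygen and raises the acidity of the C5 methylene, so DBU forms the phosphonate carbanion, which attacks the C6 formyl group; the β-oxido phosphonate closes to an oxaphosphetane that fragments with loss of lithium diethyl phosphate. The closest known reaction type is the Masamune–Roush Horner–Wadsworth–Emmons macro-olefination of phosphonate aldehydes. The 30-membered ring is closed end to end by this intramolecular C5=C6 olefination of the seco diester, and slow addition at about 1 mM should favour ring over dimer. No stereocentre is created; the E geometry should follow from reversible addition and equilibration of the stabilised adducts under thermodynamic control. Site selectivity rests on the substrate: the carbon next to the formyl group is vinylic and cannot enolise, the C5' methylene carries no phosphoryl group and so is neither deprotonated nor prone to lose the C6' methoxy group, and esters and silyl ethers are inert to the amidine. The dienyl oxirane, the most acid-sensitive unit, only comes into being here and meets nothing harsher than DBU and LiCl.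

Step 28
Reactants: 41 macrocyclic bis-triethylsilyl ether
Product: 42 target CNP0284709.4
Conditions: HF·pyridine, excess pyridine, THF, 0 °C
Reagents that add atoms: none
Why: Buffered fluoride desilylation removes the two triethylsilyl ethers under near-neutral conditions that the dienyl oxirane and the triene should survive.

**Compound list**

1 | (E)-but-2-enal (crotonaldehyde) | C/C=C/C=O | starting material
2 | 1-methoxy-2-methyl-1-(trimethylsilyloxy)prop-1-ene | COC(O[Si](C)(C)C)=C(C)C | starting material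
3 | methyl (3S,4E)-3-hydroxy-2,2-dimethylhex-4-enoate | C/C=C/[C@H](O)C(C)(C)C(=O)OC | intermediate
4 | methyl (3S,4E)-2,2-dimethyl-3-(triethylsilyloxy)hex-4-enoate | C/C=C/[C@H](O[Si](CC)(CC)CC)C(C)(C)C(=O)OC | intermediate
5 | (3S,4E)-2,2-dimethyl-3-(triethylsilyloxy)hex-4-en-1-ol | C/C=C/[C@H](O[Si](CC)(CC)CC)C(C)(C)CO | intermediate
6 | (3S,4E)-2,2-dimethyl-3-(triethylsilyloxy)hex-4-enal | C/C=C/[C@H](O[Si](CC)(CC)CC)C(C)(C)C=O | intermediate
7 | allenylboronic acid pinacol ester | C=C=CB1OC(C)(C)C(C)(C)O1 | starting material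
8 | (4S,6S,7E)-5,5-dimethyl-6-(triethylsilyloxy)non-7-en-1-yn-4-ol | C/C=C/[C@H](O[Si](CC)(CC)CC)C(C)(C)[C@@H](O)CC#C | intermediate
9 | ethyl (2Z)-3-iodoprop-2-enoate | CCOC(=O)/C=C\I | starting material
10 | (2Z)-3-iodoprop-2-en-1-ol | OC/C=C\I | intermediate
11 | (2Z,7S,9S,10E)-8,8-dimethyl-9-(triethylsilyloxy)dodeca-2,10-dien-4-yne-1,7-diol | C/C=C/[C@H](O[Si](CC)(CC)CC)C(C)(C)[C@@H](O)CC#C/C=C\CO | intermediate
12 | {(2S,3R)-3-[(4S,6S,7E)-4-hydroxy-5,5-dimethyl-6-(triethylsilyloxy)non-7-en-1-yn-1-yl]oxiran-2-yl}methanol | C/C=C/[C@H](O[Si](CC)(CC)CC)C(C)(C)[C@@H](O)CC#C[C@H]1O[C@H]1CO | intermediate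
13 | {(2S,3R)-3-[(1Z,4S,6S,7E)-4-hydroxy-5,5-dimethyl-6-(triethylsilyloxy)nona-1,7-dien-1-yl]oxiran-2-yl}methanol | C/C=C/[C@H](O[Si](CC)(CC)CC)C(C)(C)[C@@H](O)C/C=C\[C@H]1O[C@H]1CO | intermediate
14 | (2R,3R)-3-[(1Z,4S,6S,7E)-4-hydroxy-5,5-dimethyl-6-(triethylsilyloxy)nona-1,7-dien-1-yl]oxirane-2-carbaldehyde | C/C=C/[C@H](O[Si](CC)(CC)CC)C(C)(C)[C@@H](O)C/C=C\[C@H]1O[C@H]1C=O | intermediate
15 | (triphenylphosphoranylidene)acetaldehyde | O=CC=P(c1ccccc1)(c1ccccc1)c1ccccc1 | starting material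
16 | (2E)-3-{(2S,3R)-3-[(1Z,4S,6S,7E)-4-hydroxy-5,5-dimethyl-6-(triethylsilyloxy)nona-1,7-dien-1-yl]oxiran-2-yl}prop-2-enal | C/C=C/[C@H](O[Si](CC)(CC)CC)C(C)(C)[C@@H](O)C/C=C\[C@H]1O[C@H]1/C=C/C=O | intermediate
17 | (4R,6S,7E)-5,5-dimethyl-6-(triethylsilyloxy)non-7-en-1-yn-4-ol | C/C=C/[C@H](O[Si](CC)(CC)CC)C(C)(C)[C@H](O)CC#C | intermediate
18 | (Z)-1,2-dichloroethene | Cl/C=C\Cl | starting material
19 | (1Z,6R,8S,9E)-1-chloro-7,7-dimethyl-8-(triethylsilyloxy)undeca-1,9-dien-3-yn-6-ol | C/C=C/[C@H](O[Si](CC)(CC)CC)C(C)(C)[C@H](O)CC#C/C=C\Cl | intermediate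
20 | 3-(triisopropylsilyl)prop-2-ynal | O=CC#C[Si](C(C)C)(C(C)C)C(C)C | starting material
21 | 1-methoxy-1-(trimethylsilyloxy)ethene | COC(=C)O[Si](C)(C)C | starting material
22 | methyl (3R)-5-(triisopropylsilyl)-3-(trimethylsilyloxy)pent-4-ynoate | CC(C)[Si](C(C)C)(C(C)C)C#C[C@H](O[Si](C)(C)C)CC(=O)OC | intermediate
23 | methyl (3R)-3-hydroxy-5-(triisopropylsilyl)pent-4-ynoate | CC(C)[Si](C(C)C)(C(C)C)C#C[C@H](O)CC(=O)OC | intermediate
24 | methyl (3R)-3-methoxy-5-(triisopropylsilyl)pent-4-ynoate | CC(C)[Si](C(C)C)(C(C)C)C#C[C@H](OC)CC(=O)OC | intermediate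
25 | (3R)-3-methoxy-5-(triisopropylsilyl)pent-4-ynoic acid | CC(C)[Si](C(C)C)(C(C)C)C#C[C@H](OC)CC(=O)O | intermediate
26 | methyl L-serinate hydrochloride | [Cl-].COC(=O)[C@@H]([NH3+])CO | starting material
27 | methyl N-[(3R)-3-methoxy-5-(triisopropylsilyl)pent-4-ynoyl]-L-serinate | CC(C)[Si](C(C)C)(C(C)C)C#C[C@H](OC)CC(=O)N[C@@H](CO)C(=O)OC | intermediate
28 | methyl (4S)-2-[(2R)-2-methoxy-4-(triisopropylsilyl)but-3-yn-1-yl]-4,5-dihydro-1,3-oxazole-4-carboxylate | CC(C)[Si](C(C)C)(C(C)C)C#C[C@H](OC)CC1=N[C@@H](CO1)C(=O)OC | intermediate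
29 | methyl 2-[(2R)-2-methoxy-4-(triisopropylsilyl)but-3-yn-1-yl]-1,3-oxazole-4-carboxylate | CC(C)[Si](C(C)C)(C(C)C)C#C[C@H](OC)Cc1nc(co1)C(=O)OC | intermediate
30 | methyl 2-[(2R)-2-methoxybut-3-yn-1-yl]-1,3-oxazole-4-carboxylate | C#C[C@H](OC)Cc1nc(co1)C(=O)OC | intermediate
31 | methyl 2-[(2R,5Z,10R,12S,13E)-10-hydroxy-2-methoxy-11,11-dimethyl-12-(triethylsilyloxy)pentadeca-5,13-diene-3,7-diyn-1-yl]-1,3-oxazole-4-carboxylate | C/C=C/[C@H](O[Si](CC)(CC)CC)C(C)(C)[C@H](O)CC#C/C=C\C#C[C@H](OC)Cc1nc(co1)C(=O)OC | intermediate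
32 | methyl 2-[(2R,3Z,5Z,7Z,10R,12S,13E)-10-hydroxy-2-methoxy-11,11-dimethyl-12-(triethylsilyloxy)pentadeca-3,5,7,13-tetraen-1-yl]-1,3-oxazole-4-carboxylate | C/C=C/[C@H](O[Si](CC)(CC)CC)C(C)(C)[C@H](O)C\C=C/C=C\C=C/[C@H](OC)Cc1nc(co1)C(=O)OC | intermediate
33 | methyl 2-(chloromethyl)-1,3-oxazole-4-carboxylate | COC(=O)c1coc(CCl)n1 | starting material
34 | methyl 2-[(diethoxyphosphoryl)methyl]-1,3-oxazole-4-carboxylate | COC(=O)c1coc(CP(=O)(OCC)OCC)n1 | intermediate
35 | 2-[(diethoxyphosphoryl)methyl]-1,3-oxazole-4-carboxylic acid | OC(=O)c1coc(CP(=O)(OCC)OCC)n1 | intermediate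
36 | 2-[(diethoxyphosphoryl)methyl]-1,3-oxazole-4-carboxylic 2,4,6-trichlorobenzoic anhydride | O=C(OC(=O)c1c(Cl)cc(Cl)cc1Cl)c1coc(CP(=O)(OCC)OCC)n1 | intermediate
37 | methyl 2-[(2R,3Z,5Z,7Z,10R,12S,13E)-10-({2-[(diethoxyphosphoryl)methyl]-1,3-oxazole-4-carbonyl}oxy)-2-methoxy-11,11-dimethyl-12-(triethylsilyloxy)pentadeca-3,5,7,13-tetraen-1-yl]-1,3-oxazole-4-carboxylate | C/C=C/[C@H](O[Si](CC)(CC)CC)C(C)(C)[C@H](OC(=O)c1coc(CP(=O)(OCC)OCC)n1)C\C=C/C=C\C=C/[C@H](OC)Cc1nc(co1)C(=O)OC | intermediate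
38 | 2-[(2R,3Z,5Z,7Z,10R,12S,13E)-10-({2-[(diethoxyphosphoryl)methyl]-1,3-oxazole-4-carbonyl}oxy)-2-methoxy-11,11-dimethyl-12-(triethylsilyloxy)pentadeca-3,5,7,13-tetraen-1-yl]-1,3-oxazole-4-carboxylic acid | C/C=C/[C@H](O[Si](CC)(CC)CC)C(C)(C)[C@H](OC(=O)c1coc(CP(=O)(OCC)OCC)n1)C\C=C/C=C\C=C/[C@H](OC)Cc1nc(co1)C(=O)O | intermediate
39 | mixed anhydride of acid 38 with 2,4,6-trichlorobenzoic acid | C/C=C/[C@H](O[Si](CC)(CC)CC)C(C)(C)[C@H](OC(=O)c1coc(CP(=O)(OCC)OCC)n1)C\C=C/C=C\C=C/[C@H](OC)Cc1nc(co1)C(=O)OC(=O)c1c(Cl)cc(Cl)cc1Cl | intermediate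
40 | seco phosphonate aldehyde: (1Z,4S,6S,7E)-5,5-dimethyl-1-{(2R,3S)-3-[(1E)-3-oxoprop-1-en-1-yl]oxiran-2-yl}-6-(triethylsilyloxy)nona-1,7-dien-4-yl ester of acid 38 | C/C=C/[C@H](O[Si](CC)(CC)CC)C(C)(C)[C@@H](OC(=O)c1coc(n1)C[C@@H](OC)/C=C\C=C/C=C\C[C@@H](OC(=O)c1coc(n1)CP(=O)(OCC)OCC)C(C)(C)[C@@H](O[Si](CC)(CC)CC)/C=C/C)C/C=C\[C@H]2O[C@H]2/C=C/C=O | intermediate
41 | macrocyclic bis-triethylsilyl ether (16,16'-di-O-triethylsilyl derivative of the target; 30-membered ring with E C5=C6) | C/C=C/[C@H](O[Si](CC)(CC)CC)C(C)(C)[C@@H]1C/C=C\[C@H]2O[C@H]2/C=C/C=C/c2nc(co2)C(=O)O[C@@H](C(C)(C)[C@@H](O[Si](CC)(CC)CC)/C=C/C)C\C=C/C=C\C=C/[C@H](OC)Cc2nc(co2)C(=O)O1 | intermediate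
42 | CNP0284709.4 | C/C=C/[C@H](O)C(C)(C)[C@@H]1C/C=C\[C@H]2O[C@H]2/C=C/C=C/c2nc(co2)C(=O)O[C@@H](C(C)(C)[C@@H](O)/C=C/C)C\C=C/C=C\C=C/[C@H](OC)Cc2nc(co2)C(=O)O1 | target

**Step count and risks**

Total: 28 steps. Longest linear sequence: 13 steps (1–4, 12, 13, 20, 21, 24–28); the branches through 14–19 and through 5, 7–11 are equally long.

Steps most likely to fail:

Step 27 (macro-olefination). The competing process is intermolecular olefination leading to dimers and oligomers if the effective concentration is too high, together with slow base-induced degradation of the vinyl oxirane during a long addition. Fallback: the order of the two ring-forming bonds is reversed, setting out from enal 16 and phosphonate acid 38. An intermolecular Masamune–Roush olefination (LiCl, DBU 3 equiv, MeCN, 0.1 M, rt) should form C5=C6 first and give the seco hydroxy acid F1. Yamaguchi macrolactonisation (2,4,6-Cl3C6H2COCl, Et3N, THF; then slow addition to DMAP in toluene at 1 mM, rt) then forms the O14–C1' ester and closes the 30-membered ring, rejoining the route at 41.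

Step 9 (Lindlar reduction). The process at risk is hydrogenolytic opening of the propargylic and then allylic C–O bond of the oxirane on the palladium surface, or over-reduction past the alkene. Fallback: the alkyne is reduced before the oxirane exists, setting out from enynediol 11. Zn(Cu/Ag) in MeOH/H2O reduces the conjugated enyne to the (2Z,4Z)-dienediol F2. Sharpless epoxidation (Ti(OiPr)4, L-(+)-diethyl tartrate, t-BuOOH, CH2Cl2, −20 °C) then epoxidises only the allylic-alcohol alkene with the same facial sense, rejoining the route at 13.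

Step 21 (double Zn(Cu/Ag) reduction). The processes at risk are incomplete reduction of one triple bond, over-reduction, and Z to E drift of the forming triene on the metal surface. Fallback: the three Z alkenes are brought in preformed and joined by Stille couplings, setting out from alkynes 17 and 30. Alkyne 17 is iodinated (N-iodosuccinimide, AgNO3 cat., acetone) to the iodoalkyne F3, which diimide (2-nitrobenzenesulfonyl hydrazide, Et3N, THF/i-PrOH) reduces to the (Z)-vinyl iodide F4. Stille coupling of F4 with excess (Z)-1,2-bis(tributylstannyl)ethene (PdCl2(MeCN)2, DMF, rt) gives the (1Z,3Z)-dienylstannane F5. Alkyne 30 is taken the same way through the iodoalkyne F6 to the (Z)-vinyl iodide F7. A second Stille coupling of F5 with F7 (Pd2(dba)3, AsPh3, DMF, rt) forms C8'–C9' and rejoins the route at 32.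

**Further compounds**

F1 | step 27 | seco hydroxy acid (E C5=C6 in place, free C14 hydroxyl and free C1' carboxylic acid, both C16 oxygens as triethylsilyl ethers) | C/C=C/[C@H](O[Si](CC)(CC)CC)C(C)(C)[C@@H](O)C/C=C\[C@H]1O[C@H]1/C=C/C=C/c1nc(co1)C(=O)O[C@@H](C(C)(C)[C@@H](O[Si](CC)(CC)CC)/C=C/C)C\C=C/C=C\C=C/[C@H](OC)Cc1nc(co1)C(=O)O
F2 | step 9 | (2Z,4Z,7S,9S,10E)-8,8-dimethyl-9-(triethylsilyloxy)dodeca-2,4,10-triene-1,7-diol | C/C=C/[C@H](O[Si](CC)(CC)CC)C(C)(C)[C@@H](O)C/C=C\C=C/CO
F3 | step 21 | (4R,6S,7E)-1-iodo-5,5-dimethyl-6-(triethylsilyloxy)non-7-en-1-yn-4-ol | C/C=C/[C@H](O[Si](CC)(CC)CC)C(C)(C)[C@H](O)CC#CI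
F4 | step 21 | (1Z,4R,6S,7E)-1-iodo-5,5-dimethyl-6-(triethylsilyloxy)nona-1,7-dien-4-ol | C/C=C/[C@H](O[Si](CC)(CC)CC)C(C)(C)[C@H](O)C/C=C\I
F5 | step 21 | (1Z,3Z,6R,8S,9E)-7,7-dimethyl-1-(tributylstannyl)-8-(triethylsilyloxy)undeca-1,3,9-trien-6-ol | C/C=C/[C@H](O[Si](CC)(CC)CC)C(C)(C)[C@H](O)C\C=C/C=C\[Sn](CCCC)(CCCC)CCCC
F6 | step 21 | methyl 2-[(2R)-4-iodo-2-methoxybut-3-yn-1-yl]-1,3-oxazole-4-carboxylate | IC#C[C@H](OC)Cc1nc(co1)C(=O)OC
F7 | step 21 | methyl 2-[(2R,3Z)-4-iodo-2-methoxybut-3-en-1-yl]-1,3-oxazole-4-carboxylate | I/C=C\[C@H](OC)Cc1nc(co1)C(=O)OC
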